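**Retrosynthetic overview**

1. Locants follow the terpenoid skeleton: left decalin ring A = C5–C10, ring B = C1–C5 + C10 (methyls on C4, C8, C9; arylmethyl on C9); linker C11–C12; right decalin primed (ring C = C5'–C10', ring D = C1'–C5' + C10'; methyls on C4' twice, C8', C9'). Target 36 ⇐ sulfation of hydroquinone 35 ⇐ dimethyl ether 33 ⇐ enol triflate 32.
2. Key disconnection C4–C12: 32 ⇐ copper-catalysed conjugate addition of the primary Grignard reagent 30 (whole right decalin plus C11–C12) to left enone 13, with O-triflation of the enolate. The enabling feature is the s-cis enone O=C6–C5=C4 of 13 (C6 carbonyl in ring A, C5=C4 exocyclic to ring A and inside ring B) next to the sp3 fusion carbon C10, whose axial hydrogen marks the face on which C4 is attacked. The C6 oxygen is a temporary activating group, removed in step 17.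
3. Left enone 13: ring A from 2-methylcyclohex-2-en-1-one (asymmetric conjugate addition/benzylation sets C10 and C9; 1,3-carbonyl transposition; methylcuprate sets C8); ring B last, by aldol condensation forming C5=C4.
4. Right bromide 29: ring D from 4,4-dimethylcyclohex-2-en-1-one (CBS reduction, anti-SN2' relay to C5'); ring C by palladium-catalysed enolate–alkenyl bromide coupling with in situ methylation at C9'; C8' by methylenation/hydrogenation.
5. Ring order: A then B (left), D then C (right), union of the halves at C4–C12, then unveiling and sulfation of the hydroquinone.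

Key step: step 16

Assumption: the target is drawn as the free bis(hydrogen sulfate); step 19 therefore ends with a cation exchange to the acid form (the disodium salt would be preferred for storage).
Remark: where a name carries no CIP descriptor, the configuration is that of the SMILES in the compound list, described with the locants above.

**Route**

Step 1
Reactants: 1 2-methylcyclohex-2-en-1-one; 2 2-(3-chloropropyl)-2-methyl-1,3-dioxolane; 3 2,5-dimethoxybenzyl bromide
Product: 6 ketone (2S,3S)-2-(2,5-dimethoxybenzyl)-2-methyl-3-[3-(2-methyl-1,3-dioxolan-2-yl)propyl]cyclohexan-1-one, via Grignard reagent 4 (not isolated), via magnesium enolate 5 (not isolated)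
Conditions: 2, Mg, THF, 50 °C; then 1, Cu(OTf)2 (3 mol %), chiral hydroxyalkyl imidazolinium carbene precursor (4 mol %, antipode chosen for 3S), Et2O, −10 °C; then 3, DMPU, −10 °C to rt
Reagents that add atoms: none
Why: Copper–N-heterocyclic carbene catalysed asymmetric conjugate addition of the alkyl Grignard reagent to the α-methyl enone sets C10 under catalyst control, and the magnesium enolate is then C-benzylated anti to the new C10 substituent, which sets the quaternary C9 (tandem conjugate addition–enolate alkylation).

Step 2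
Reactants: 6 ketone from step 1
Product: 8 enol triflate of 6 (OTf on C8; C7=C8), via potassium enolate 7 (not isolated)
Conditions: KN(SiMe3)2, THF, −78 °C; then PhNTf2, −78 °C to 0 °C
Reagents that add atoms: N-phenylbis(trifluoromethanesulfonimide), O=S(=O)(N(c1ccccc1)S(=O)(=O)C(F)(F)F)C(F)(F)F
Why: Enolate O-triflation: because C9 is quaternary the ketone can enolise only towards C7, so a single enol triflate should form.

Step 3
Reactants: 8 enol triflate
Product: 9 3-(2,5-dimethoxybenzyl)-3-methyl-4-[3-(2-methyl-1,3-dioxolan-2-yl)propyl]cyclohex-1-ene (C7=C8; benzyl and side chain trans)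
Conditions: Pd(OAc)2 (5 mol %), PPh3 (10 mol %), HCO2H, n-Bu3N, DMF, 60 °C
Reagents that add atoms: none
Why: Palladium-catalysed transfer hydrogenolysis of the enol triflate with formate replaces OTf by H and leaves ketal, arene and stereocentres untouched.

Step 4
Reactants: 9 cyclohexene
Product: 10 4-(2,5-dimethoxybenzyl)-4-methyl-5-[3-(2-methyl-1,3-dioxolan-2-yl)propyl]cyclohex-2-en-1-one (C6 ketone; C7=C8)
Conditions: Rh2(cap)4 (dirhodium tetrakis(caprolactamate), 1 mol %), t-BuOOH, K2CO3, CH2Cl2, rt
Reagents that add atoms: tert-butyl hydroperoxide, CC(C)(C)OO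
Why: Dirhodium-catalysed allylic oxidation with t-BuOOH: C6 is the only allylic CH2 (C9 is quaternary) and the allyl radical is trapped at its unhindered C6 terminus, so the 1,3-transposed enone should result.

Step 5
Reactants: 10 enone
Product: 11 4-(2,5-dimethoxybenzyl)-3,4-dimethyl-5-[3-(2-methyl-1,3-dioxolan-2-yl)propyl]cyclohexan-1-one (3-methyl cis to benzyl; trans to 4-methyl and to the side chain)
Conditions: MeLi, CuI, Et2O, 0 °C (Me2CuLi); then 10, −20 °C to 0 °C; aq. NH4Cl
Reagents that add atoms: lithium dimethylcuprate, [Li+].C[Cu-]C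
Why: Gilman conjugate addition: in the half-chair with the C10 chain pseudo-equatorial the 9-methyl is pseudo-axial, so the methyl group enters C8 anti to it and trans to the C10 chain, which sets C8 cis to the arylmethyl group.

Step 6
Reactants: 11 ketal ketone
Product: 13 left enone 4-(2,5-dimethoxybenzyl)-3,4,8-trimethyl-3,4,4a,5,6,7-hexahydronaphthalen-1(2H)-one (C6 ketone; C5=C4), via diketone 12 (not isolated)
Conditions: 1 M HCl, THF, rt; then KOH, MeOH, 65 °C
Reagents that add atoms: none
Why: Acidic ketal hydrolysis followed by base-mediated intramolecular aldol condensation: only the C5 enolate attacking the C4 ketone (6-(enolexo)-exo-trig) gives a fused ring that can dehydrate, and no stereocentre is α to a carbonyl.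

Step 7
Reactants: 14 4,4-dimethylcyclohex-2-en-1-one
Product: 16 2-bromo-4,4-dimethylcyclohex-2-en-1-one, via dibromide 15 (not isolated)
Conditions: Br2, CH2Cl2, 0 °C; then Et3N, 0 °C to rt
Reagents that add atoms: bromine, BrBr
Why: Bromine adds across the enone and triethylamine then removes HBr from the α-bromo ketone (bromination–dehydrobromination) to give the α-bromo enone.

Step 8
Reactants: 16 bromo enone
Product: 17 (R)-2-bromo-4,4-dimethylcyclohex-2-en-1-ol
Conditions: (S)-2-methyl-CBS-oxazaborolidine (20 mol %), BH3·SMe2, THF, −20 °C; MeOH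
Reagents that add atoms: none
Why: Corey–Bakshi–Shibata reduction, in which the bromoalkenyl arm is the large group so that the (S)-catalyst should give the (R)-carbinol, the stereocentre later relayed to C5'.

Step 9
Reactants: 17 allylic alcohol
Product: 18 (R)-2-bromo-4,4-dimethylcyclohex-2-en-1-yl pyridine-2-carboxylate
Conditions: picolinic acid, DCC, DMAP (cat.), CH2Cl2, rt
Reagents that add atoms: picolinic acid, OC(=O)c1ccccn1
Why: Steglich esterification installs the chelating picolinate leaving group with retention at the carbinol carbon.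

Step 10
Reactants: 18 picolinate; 19 2-(2-bromoethyl)-2-methyl-1,3-dioxolane
Product: 22 (R)-4-(2-bromo-6,6-dimethylcyclohex-2-en-1-yl)butan-2-one, via Grignard reagent 20 (not isolated), via ketal 21 (not isolated)
Conditions: 19, Mg, THF, 25 °C; then 18, CuBr·SMe2 (20 mol %), THF, −40 °C to 0 °C; then 1 M HCl, THF, rt
Reagents that add atoms: water, O
Why: Copper-catalysed anti-SN2' substitution of the allylic picolinate by the Grignard reagent (magnesium chelation by the picolinate directs γ-attack) transfers the carbinol configuration to C5' on the opposite ring face and leaves the alkenyl bromide untouched, after which aqueous acid unmasks the methyl ketone.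

Step 11
Reactants: 22 methyl ketone
Product: 24 (R)-1-(2-bromo-6,6-dimethylcyclohex-2-en-1-yl)-6-[(tert-butyldimethylsilyl)oxy]hexan-3-one, via lithium enolate 23 (not isolated)
Conditions: LiN(i-Pr)2, THF, −78 °C; then ICH2CH2OSiMe2t-Bu, HMPA, −78 °C to −20 °C
Reagents that add atoms: tert-butyl(2-iodoethoxy)dimethylsilane, CC(C)(C)[Si](C)(C)OCCI
Why: Kinetic deprotonation of the methyl ketone on the CH3 side and SN2 alkylation of the terminal lithium enolate (enolate alkylation) attaches C11–C12 to the future C9'.

Step 12
Reactants: 24 bromo ketone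
Product: 26 1-[2-(tert-butyldimethylsilyloxy)ethyl]-1,5,5-trimethyl-3,4,4a,5,6,7-hexahydronaphthalen-2(1H)-one (C8' ketone; C1'=C10'; 9'-methyl cis to H-5'), via potassium dienolate 25 (not isolated)
Conditions: Pd(PPh3)4 (10 mol %), KOt-Bu (2.1 equiv), THF, 60 °C; then MeI, 0 °C to rt
Reagents that add atoms: iodomethane, CI
Why: Palladium-catalysed intramolecular α-alkenylation of the ketone enolate with the alkenyl bromide closes ring C (six-membered palladacycle, C9'–C10' reductive elimination), the second equivalent of base converts the product into the C8'–C9'–C10'–C1' dienolate, and methyl iodide alkylates C9' axially on the face of H-5', the only face that leads directly to a chair of ring C, which sets C9'.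

Step 13
Reactants: 26 ketone
Product: 27 exocyclic alkene (C8'=CH2 in place of the ketone)
Conditions: Ph3PCH3Br, KOt-Bu, toluene, 90 °C
Reagents that add atoms: methyltriphenylphosphonium bromide, C[P+](c1ccccc1)(c1ccccc1)c1ccccc1.[Br-]
Why: Wittig methylenation of the C8' ketone, which has no epimerisable neighbour, gives the exocyclic alkene.

Step 14
Reactants: 27 diene
Product: 28 tert-butyl{2-[(1R,2S,4aR)-1,2,5,5-tetramethyl-1,2,3,4,4a,5,6,7-octahydronaphthalen-1-yl]ethoxy}dimethylsilane
Conditions: H2 (3 atm), RhCl(PPh3)3 (10 mol %), benzene, rt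
Reagents that add atoms: none
Why: Homogeneous hydrogenation with RhCl(PPh3)3 reduces the 1,1-disubstituted alkene but not the trisubstituted C1'=C10' alkene, and hydrogen is delivered to C8' anti to the axial 9'-methyl, so the new methyl ends equatorial and cis to it.

Step 15
Reactants: 28 silyl ether
Product: 29 (1R,2S,4aR)-1-(2-bromoethyl)-1,2,5,5-tetramethyl-1,2,3,4,4a,5,6,7-octahydronaphthalene
Conditions: Ph3PBr2, CH2Cl2, rt
Reagents that add atoms: triphenylphosphine dibromide, BrP(Br)(c1ccccc1)(c1ccccc1)c1ccccc1
Why: Triphenylphosphine dibromide converts the primary silyl ether directly into the bromide through an alkoxyphosphonium bromide (Appel-type SN2), without touching the stereocentres.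

Step 16
Reactants: 29 right-hand bromide; 13 left enone
Product: 32 coupled enol triflate (OTf on C6; C5=C6; C4 quaternary), via Grignard reagent 30 (not isolated), via magnesium enolate 31 (not isolated)
Conditions: 29 (1.3 equiv), Mg, THF, 45 °C; then 13, CuBr·SMe2 (20 mol %), THF, −30 °C to 0 °C; then N-(5-chloropyridin-2-yl)bis(trifluoromethanesulfonimide), −78 °C to rt
Reagents that add atoms: N-(5-chloropyridin-2-yl)bis(trifluoromethanesulfonimide) (Comins' reagent), FC(F)(F)S(=O)(=O)N(c1ccc(Cl)cn1)S(=O)(=O)C(F)(F)F
Why: The alkylcopper species formed from 30 adds to C4, the β-carbon of the s-cis enone O=C6–C5=C4 (π-complex, oxidative addition to a trivalent copper β-cuprio enolate, reductive elimination), and the C5=C6 magnesium enolate, formed as a single regioisomer, is O-triflated in the same flask. The closest known reaction is the copper-catalysed addition of Grignard reagents to pulegone-type 2-alkylidenecyclohexanones, which builds a quaternary carbon on the same tetrasubstituted s-cis motif, combined with standard enolate trapping by a triflimide. No ring is closed; the step forms the C4–C12 bond that unites the two decalins, completes the carbon skeleton and fixes the position of the future C5=C6 double bond. The new quaternary stereocentre C4 is substrate-controlled: the sp3 fusion carbon C10 locks ring B with C9 equatorial and H-10 axial, and only attack on the face of H-10 lets C4 pyramidalise directly into the chair, so C12 should enter axially, syn to H-10, as in the target. The step needs 1,4- over 1,2-selectivity, which the fixed s-cis geometry and the hindered C6 carbonyl should secure, and it needs no matching between the partners because the stereocentres of 30 are remote from the reacting carbon.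

Step 17
Reactants: 32 enol triflate
Product: 33 hydroquinone dimethyl ether (2,5-dimethoxyaryl analogue of the target)
Conditions: Pd(OAc)2 (10 mol %), PPh3 (20 mol %), HCO2H, n-Bu3N, DMF, 70 °C
Reagents that add atoms: none
Why: Palladium-catalysed formate reduction of the enol triflate leaves the double bond exactly where the enolate was (C5=C6) and removes the temporary C6 oxygen.

Step 18
Reactants: 33 dimethyl ether
Product: 35 hydroquinone (desulfated target), via quinone 34 (not isolated)
Conditions: (NH4)2Ce(NO3)6, MeCN/H2O, 0 °C; then Na2S2O4, H2O/Et2O, rt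
Reagents that add atoms: water, O
Why: Oxidative demethylation of the 1,4-dimethoxyarene by the cerium oxidant gives the benzoquinone, which dithionite reduces to the hydroquinone, while the unactivated trisubstituted alkenes should survive at 0 °C.

Step 19
Reactants: 35 hydroquinone
Product: 36 target
Conditions: SO3·pyridine, pyridine, 50 °C; then Dowex 50W (H+ form), MeOH/H2O, 0 °C
Reagents that add atoms: sulfur trioxide–pyridine complex, [O-]S(=O)(=O)[n+]1ccccc1
Why: O-Sulfation of both phenols with the sulfur trioxide–pyridine complex (aryl sulfate formation) followed by cation exchange gives the bis(hydrogen sulfate).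

**Compound list**

1 | 2-methylcyclohex-2-en-1-one | CC1=CCCCC1=O | starting material
2 | 2-(3-chloropropyl)-2-methyl-1,3-dioxolane | CC1(CCCCl)OCCO1 | starting material
3 | 2,5-dimethoxybenzyl bromide | COc1ccc(OC)c(CBr)c1 | starting material
4 | [3-(2-methyl-1,3-dioxolan-2-yl)propyl]magnesium chloride (not isolated) | CC1(CCC[Mg]Cl)OCCO1 | intermediate
5 | chloromagnesium enolate after conjugate addition (C8–O, C8=C9; C10 set; not isolated) | CC1=C(O[Mg]Cl)CCC[C@H]1CCCC1(C)OCCO1 | intermediate
6 | (2S,3S)-2-(2,5-dimethoxybenzyl)-2-methyl-3-[3-(2-methyl-1,3-dioxolan-2-yl)propyl]cyclohexan-1-one | O=C1CCC[C@@H](CCCC2(C)OCCO2)[C@]1(C)Cc1cc(OC)ccc1OC | intermediate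
7 | potassium enolate of 6 (C7=C8; not isolated) | [K+].[O-]C1=CCC[C@@H](CCCC2(C)OCCO2)[C@]1(C)Cc1cc(OC)ccc1OC | intermediate
8 | enol triflate of 6 (OTf on C8) | FC(F)(F)S(=O)(=O)OC1=CCC[C@@H](CCCC2(C)OCCO2)[C@]1(C)Cc1cc(OC)ccc1OC | intermediate
9 | 3-(2,5-dimethoxybenzyl)-3-methyl-4-[3-(2-methyl-1,3-dioxolan-2-yl)propyl]cyclohex-1-ene (substituents trans) | C1=CCC[C@@H](CCCC2(C)OCCO2)[C@]1(C)Cc1cc(OC)ccc1OC | intermediate
10 | 4-(2,5-dimethoxybenzyl)-4-methyl-5-[3-(2-methyl-1,3-dioxolan-2-yl)propyl]cyclohex-2-en-1-one | C1=CC(=O)C[C@@H](CCCC2(C)OCCO2)[C@]1(C)Cc1cc(OC)ccc1OC | intermediate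
11 | 4-(2,5-dimethoxybenzyl)-3,4-dimethyl-5-[3-(2-methyl-1,3-dioxolan-2-yl)propyl]cyclohexan-1-one (3-Me cis to benzyl) | C[C@@H]1CC(=O)C[C@@H](CCCC2(C)OCCO2)[C@]1(C)Cc1cc(OC)ccc1OC | intermediate
12 | 4-(2,5-dimethoxybenzyl)-3,4-dimethyl-5-(4-oxopentyl)cyclohexan-1-one (not isolated) | C[C@@H]1CC(=O)C[C@@H](CCCC(C)=O)[C@]1(C)Cc1cc(OC)ccc1OC | intermediate
13 | left enone, 4-(2,5-dimethoxybenzyl)-3,4,8-trimethyl-3,4,4a,5,6,7-hexahydronaphthalen-1(2H)-one (8-Me and ArCH2 cis; H-10 cis to ArCH2) | C[C@@H]1CC(=O)C2=C(C)CCC[C@H]2[C@]1(C)Cc1cc(OC)ccc1OC | intermediate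
14 | 4,4-dimethylcyclohex-2-en-1-one | CC1(C)CCC(=O)C=C1 | starting material
15 | 2,3-dibromo-4,4-dimethylcyclohexan-1-one (not isolated) | CC1(C)CCC(=O)C(Br)C1Br | intermediate
16 | 2-bromo-4,4-dimethylcyclohex-2-en-1-one | CC1(C)CCC(=O)C(Br)=C1 | intermediate
17 | (R)-2-bromo-4,4-dimethylcyclohex-2-en-1-ol | O[C@@H]1CCC(C)(C)C=C1Br | intermediate
18 | (R)-2-bromo-4,4-dimethylcyclohex-2-en-1-yl pyridine-2-carboxylate | O=C(O[C@@H]1CCC(C)(C)C=C1Br)c1ccccn1 | intermediate
19 | 2-(2-bromoethyl)-2-methyl-1,3-dioxolane | CC1(CCBr)OCCO1 | starting material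
20 | [2-(2-methyl-1,3-dioxolan-2-yl)ethyl]magnesium bromide (not isolated) | CC1(CC[Mg]Br)OCCO1 | intermediate
21 | (R)-2-[2-(2-bromo-6,6-dimethylcyclohex-2-en-1-yl)ethyl]-2-methyl-1,3-dioxolane (not isolated) | BrC1=CCCC(C)(C)[C@H]1CCC1(C)OCCO1 | intermediate
22 | (R)-4-(2-bromo-6,6-dimethylcyclohex-2-en-1-yl)butan-2-one | BrC1=CCCC(C)(C)[C@H]1CCC(C)=O | intermediate
23 | terminal lithium enolate of 22 (not isolated) | BrC1=CCCC(C)(C)[C@H]1CCC(=C)O[Li] | intermediate
24 | (R)-1-(2-bromo-6,6-dimethylcyclohex-2-en-1-yl)-6-[(tert-butyldimethylsilyl)oxy]hexan-3-one | BrC1=CCCC(C)(C)[C@H]1CCC(=O)CCCO[Si](C)(C)C(C)(C)C | intermediate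
25 | potassium dienolate (C8'–O, C8'=C9', C10'=C1'; not isolated) | [K+].[O-]C1=C(CCO[Si](C)(C)C(C)(C)C)C2=CCCC(C)(C)[C@H]2CC1 | intermediate
26 | 1-[2-(tert-butyldimethylsilyloxy)ethyl]-1,5,5-trimethyl-3,4,4a,5,6,7-hexahydronaphthalen-2(1H)-one (9'-Me cis to H-5') | CC(C)(C)[Si](C)(C)OCC[C@@]1(C)C2=CCCC(C)(C)[C@H]2CCC1=O | intermediate
27 | 8'-methylidene analogue of 26 | CC(C)(C)[Si](C)(C)OCC[C@@]1(C)C2=CCCC(C)(C)[C@H]2CCC1=C | intermediate
28 | tert-butyl{2-[(1R,2S,4aR)-1,2,5,5-tetramethyl-1,2,3,4,4a,5,6,7-octahydronaphthalen-1-yl]ethoxy}dimethylsilane | CC(C)(C)[Si](C)(C)OCC[C@@]1(C)C2=CCCC(C)(C)[C@H]2CC[C@@H]1C | intermediate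
29 | (1R,2S,4aR)-1-(2-bromoethyl)-1,2,5,5-tetramethyl-1,2,3,4,4a,5,6,7-octahydronaphthalene | BrCC[C@@]1(C)C2=CCCC(C)(C)[C@H]2CC[C@@H]1C | intermediate
30 | Grignard reagent of 29 (not isolated) | Br[Mg]CC[C@@]1(C)C2=CCCC(C)(C)[C@H]2CC[C@@H]1C | intermediate
31 | bromomagnesium enolate of the coupled ketone (C6–O, C5=C6; not isolated) | C[C@@H]1CC(O[Mg]Br)=C2[C@@H](CCC[C@@]2(C)CC[C@@]2(C)C3=CCCC(C)(C)[C@H]3CC[C@@H]2C)[C@]1(C)Cc1cc(OC)ccc1OC | intermediate
32 | coupled enol triflate (OTf on C6) | C[C@@H]1CC(OS(=O)(=O)C(F)(F)F)=C2[C@@H](CCC[C@@]2(C)CC[C@@]2(C)C3=CCCC(C)(C)[C@H]3CC[C@@H]2C)[C@]1(C)Cc1cc(OC)ccc1OC | intermediate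
33 | 2,5-dimethoxyaryl analogue of the target | C[C@@H]1CC=C2[C@@H](CCC[C@@]2(C)CC[C@@]2(C)C3=CCCC(C)(C)[C@H]3CC[C@@H]2C)[C@]1(C)Cc1cc(OC)ccc1OC | intermediate
34 | corresponding 2-substituted 1,4-benzoquinone (not isolated) | C[C@@H]1CC=C2[C@@H](CCC[C@@]2(C)CC[C@@]2(C)C3=CCCC(C)(C)[C@H]3CC[C@@H]2C)[C@]1(C)CC1=CC(=O)C=CC1=O | intermediate
35 | hydroquinone (desulfated target) | C[C@@H]1CC=C2[C@@H](CCC[C@@]2(C)CC[C@@]2(C)C3=CCCC(C)(C)[C@H]3CC[C@@H]2C)[C@]1(C)Cc1cc(O)ccc1O | intermediate
36 | target | C[C@@H]1CC=C2[C@@H](CCC[C@@]2(C)CC[C@@]2(C)C3=CCCC(C)(C)[C@H]3CC[C@@H]2C)[C@]1(C)Cc1cc(OS(=O)(=O)O)ccc1OS(=O)(=O)O | target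

**Totals**

Total step count: 19 (left branch steps 1–6, right branch steps 7–15, union and endgame steps 16–19).
Longest linear sequence: 13 steps (steps 7–19).

**Three steps most likely to fail**

Step 16. The organocopper addition to the tetrasubstituted enone may be slower than enolisation of 13 or direct 1,2-addition, so that the valuable Grignard reagent is consumed unproductively, and the facial preference at C4 may erode. The fallback sets out from 13 and returns at 33. Reduction of 13 with LiBH(s-Bu)3 (THF, −78 °C) should deliver hydride anti to the axial 8-methyl and give the axial allylic alcohol F1, with the C6–O bond on the face of H-10 and perpendicular to the C4=C5 π-bond. Esterification with 2-(diphenylphosphanyl)benzoic acid (DCC, DMAP) would give the ortho-diphenylphosphanylbenzoate F2. Treatment of F2 with Grignard reagent 30 and CuBr·SMe2 (0.5 equiv, Et2O, rt) is a phosphine-directed, copper-mediated syn-SN2' allylic substitution: copper bound to the phosphine delivers C12 to C4 on the face of the C6–O bond while the double bond shifts to C5=C6, which should give 33 directly with the same C4 configuration.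

Step 12. Oxidative addition and ring closure at the hindered alkenyl bromide may lag behind proto-debromination, and the excess base may lead to over-methylation at C7' or to loss of facial control in the methylation. The fallback sets out from 24 and returns at 26, and replaces the palladium enolate coupling by a Robinson-type closure. Miyaura borylation of 24 (bis(pinacolato)diboron, PdCl2(dppf), KOAc, dioxane, 80 °C) would give the alkenyl boronate F3. Oxidation (NaBO3, THF/H2O) would give the 1,5-diketone F4. Amine-catalysed aldol condensation (pyrrolidine, AcOH, toluene, 80 °C, chosen to limit epimerisation at C5') would give the bicyclic enone F5. Classical deconjugative α-methylation of F5 (KOt-Bu, t-BuOH, MeI) proceeds through the same dienolate 25 and should give 26.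

Step 1. The asymmetric conjugate addition to the α-substituted enone may give insufficient enantiomeric purity, and C-benzylation of the hindered magnesium enolate may be incomplete. The fallback sets out from 2 (as Grignard reagent 4) and commercial cyclohex-2-en-1-one and returns at 6; it builds the quaternary centre stepwise. CuBr·SMe2 with a Josiphos-type ferrocenyl diphosphine (t-BuOMe, −75 °C) catalyses the conjugate addition of 4 to the unsubstituted enone, the substrate class on which this catalysis is best established, and trapping of the enolate with MeI/DMPU would give the trans-2-methyl-3-alkylcyclohexanone F6. Thermodynamic silylation (Me3SiCl, NaI, Et3N, MeCN) would give the tetrasubstituted silyl enol ether F7. Regeneration of the lithium enolate from F7 with MeLi (THF, 0 °C) and alkylation with bromide 3 in the presence of DMPU should give 6, the benzyl group again entering anti to the C10 substituent.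

Further compounds
F1 | step 16 | axial allylic alcohol from 13 (C6–OH cis to H-10 and to 8-Me) | C[C@@H]1C[C@H](O)C2=C(C)CCC[C@H]2[C@]1(C)Cc1cc(OC)ccc1OC
F2 | step 16 | 2-(diphenylphosphanyl)benzoate of F1 | C[C@@H]1C[C@H](OC(=O)c2ccccc2P(c2ccccc2)c2ccccc2)C2=C(C)CCC[C@H]2[C@]1(C)Cc1cc(OC)ccc1OC
F3 | step 12 | alkenyl pinacol boronate from 24 (boron on C10') | CC1(C)OB(OC1(C)C)C1=CCCC(C)(C)[C@H]1CCC(=O)CCCO[Si](C)(C)C(C)(C)C
F4 | step 12 | 1,5-diketone (C10' and C8' ketones) | O=C1CCCC(C)(C)[C@H]1CCC(=O)CCCO[Si](C)(C)C(C)(C)C
F5 | step 12 | bicyclic enone (C8' ketone; C9'=C10') | O=C1CC[C@@H]2C(C)(C)CCCC2=C1CCO[Si](C)(C)C(C)(C)C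
F6 | step 1 | trans-2-methyl-3-[3-(2-methyl-1,3-dioxolan-2-yl)propyl]cyclohexan-1-one | O=C1CCC[C@@H](CCCC2(C)OCCO2)[C@@H]1C
F7 | step 1 | trimethylsilyl enol ether of F6 (C8–OSiMe3; C8=C9) | C[Si](C)(C)OC1=C(C)[C@H](CCCC2(C)OCCO2)CCC1
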